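The route rests on disconnecting the C2=C3 bond of the pyrrole ring, after removing the two pyrrole bromines from the target. C3 is the benzylic carbon on C3a, next to the C4 bromine, and C2 is a carbon at the formic acid oxidation level bonded to N1 on C7a. An intramolecular Wittig olefination of an N-formyl group by a benzylic phosphonium ylide therefore closes the five-membered ring and should give aromatic 4,6-dibromo-1H-indole in one operation. The precursor is a 2-formamidobenzyl triphenylphosphonium bromide bearing both aryl bromines, built in four steps from 2,4-dibromo-6-nitrotoluene. Bromination with NBS at C3 and then C2 finishes 2,3,4,6-tetrabromo-1H-indole.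

Key step: step 5

Remark: the target is a planar aromatic molecule without stereocentres, so no enantiomer exists and no stereocontrol is needed; compound 1 is assumed to be a commercial chemical.

Remark on the precursor: phosphorus is attached before the nitro group is reduced, because a free 2-aminobenzyl bromide would alkylate itself. The formamide stays N-unsubstituted so that no deprotection is needed; its N–H acidity is handled by using one equivalent of base in the key step.

Step 1
Reactants: 1 1,5-dibromo-2-methyl-3-nitrobenzene (2,4-dibromo-6-nitrotoluene); 2 N-bromosuccinimide
Product: 3 1,5-dibromo-2-(bromomethyl)-3-nitrobenzene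
Conditions: NBS (1.1 equiv), AIBN (cat., in portions), PhCF3, 85 °C, N2
Reagents that add atoms: N-bromosuccinimide, O=C1CCC(=O)N1Br
Why: Wohl–Ziegler radical-chain bromination: the benzylic methyl group is the only sp3 C–H site, the nitro- and bromo-substituted ring is inert to electrophilic bromine, and the two ortho substituents slow a second hydrogen abstraction, so the reaction should stop at the monobromide.

Step 2
Reactants: 3 1,5-dibromo-2-(bromomethyl)-3-nitrobenzene; 4 triphenylphosphine
Product: 5 (2,4-dibromo-6-nitrobenzyl)triphenylphosphonium bromide
Conditions: PPh3 (1.05 equiv), toluene, 90 °C; salt collected by filtration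
Reagents that add atoms: triphenylphosphine, c1ccc(cc1)P(c1ccccc1)c1ccccc1
Why: SN2 quaternisation of the phosphine by the primary benzylic bromide, which should be far faster at 90 °C than any deoxygenation of the nitro group; the salt precipitates from toluene and is thereby freed from unreacted 1 and any gem-dibromide carried over.

Step 3
Reactants: 5 (2,4-dibromo-6-nitrobenzyl)triphenylphosphonium bromide
Product: 6 (2-amino-4,6-dibromobenzyl)triphenylphosphonium bromide
Conditions: Fe powder (5 equiv), AcOH/EtOH, 70 °C; filtration through Celite, CH2Cl2 extraction against aq NaBr
Reagents that add atoms: none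
Why: Béchamp-type reduction of the nitro group by iron in acetic acid, which should leave the aryl C–Br bonds and the benzylic C–P bond untouched and keeps the medium acidic so that the P–CH2 group is never deprotonated.

Step 4
Reactants: 6 (2-amino-4,6-dibromobenzyl)triphenylphosphonium bromide; 7 formic acid
Product: 8 [2,4-dibromo-6-(formylamino)benzyl]triphenylphosphonium bromide
Conditions: HCO2H/Ac2O (pre-mixed, 55 °C, 2 h, 2 equiv), then 6, CH2Cl2, 0 °C to rt; evaporation, trituration with Et2O, drying in vacuo over P2O5
Reagents that add atoms: acetic formic anhydride, CC(=O)OC=O (made in the flask from formic acid 7, OC=O, and acetic anhydride)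
Why: N-formylation of the aniline by the mixed anhydride, which transfers the less hindered and more electrophilic formyl group in preference to acetyl, under acidic conditions in which the phosphonium salt and its bromide counter-ion are unchanged.

Step 5
Reactants: 8 [2,4-dibromo-6-(formylamino)benzyl]triphenylphosphonium bromide
Product: 11 4,6-dibromo-1H-indole, via ylide 9 (not isolated), via oxaphosphetane 10 (not isolated)
Conditions: t-BuOK (1.05 equiv), dry toluene (0.05 M), rt to 110 °C, N2
Reagents that add atoms: none
Why: tert-Butoxide removes a proton from the P–CH2 group to give the semi-stabilised benzylic ylide 9, whose carbanionic carbon (the future C3) adds to the formamide carbonyl carbon (the future C2) to give the cis-fused oxaphosphetane 10, and cycloreversion expels triphenylphosphine oxide, forms C2=C3 and leaves the aromatic indole 11. The closest known reaction type is the intramolecular Wittig indole synthesis from (2-acylaminobenzyl)triphenylphosphonium salts, of which the formamide is the least hindered and most electrophilic member. The one ring that persists, the pyrrole ring N1–C2–C3–C3a–C7a, closes by 5-exo-trig attack on the exocyclic C=O. No stereocentre results, because the two transient sp3 centres of 10 become the sp2 atoms C2 and C3. The selectivity needed is chemoselectivity between acidic sites: the formamide N–H is about as acidic as the P–CH2 group, so only one equivalent of base is used, the unreactive amidate tautomer can return to the N–H ylide by proton transfer, and the irreversible loss of Ph3P=O at reflux drains that equilibrium, while an alkoxide does not metalate the aryl C5–H between the two bromines or attack the C–Br bonds. The five-membered geometry compensates for the low electrophilicity of an amide carbonyl, and dry conditions should keep the ylide from hydrolysing.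

Step 6
Reactants: 11 4,6-dibromo-1H-indole; 2 N-bromosuccinimide
Product: 13 2,3,4,6-tetrabromo-1H-indole, via 3,4,6-tribromo-1H-indole 12 (not isolated)
Conditions: NBS (2.05 equiv, two portions), silica gel, dry CH2Cl2, 0 °C to rt, dark; aq Na2S2O3/NaHCO3 wash
Reagents that add atoms: N-bromosuccinimide, O=C1CCC(=O)N1Br
Why: Electrophilic aromatic bromination of the indole, first at the most nucleophilic C3 and then at C2 of the 3-bromoindole 12 (directly or through a 3,3-dibromoindolenine and 1,2-bromine shift), while the benzo ring is deactivated by its two bromines and water is excluded so that no oxindole should form.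

Compound list
1 | 1,5-dibromo-2-methyl-3-nitrobenzene (2,4-dibromo-6-nitrotoluene) | Cc1c(Br)cc(Br)cc1[N+](=O)[O-] | starting material
2 | N-bromosuccinimide | O=C1CCC(=O)N1Br | starting material
3 | 1,5-dibromo-2-(bromomethyl)-3-nitrobenzene | BrCc1c(Br)cc(Br)cc1[N+](=O)[O-] | intermediate
4 | triphenylphosphine | c1ccc(cc1)P(c1ccccc1)c1ccccc1 | starting material
5 | (2,4-dibromo-6-nitrobenzyl)triphenylphosphonium bromide | [O-][N+](=O)c1cc(Br)cc(Br)c1C[P+](c1ccccc1)(c1ccccc1)c1ccccc1.[Br-] | intermediate
6 | (2-amino-4,6-dibromobenzyl)triphenylphosphonium bromide | Nc1cc(Br)cc(Br)c1C[P+](c1ccccc1)(c1ccccc1)c1ccccc1.[Br-] | intermediate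
7 | formic acid | OC=O | starting material
8 | [2,4-dibromo-6-(formylamino)benzyl]triphenylphosphonium bromide | O=CNc1cc(Br)cc(Br)c1C[P+](c1ccccc1)(c1ccccc1)c1ccccc1.[Br-] | intermediate
9 | ylide, N-{3,5-dibromo-2-[(triphenyl-λ5-phosphanylidene)methyl]phenyl}formamide | O=CNc1cc(Br)cc(Br)c1C=P(c1ccccc1)(c1ccccc1)c1ccccc1 | intermediate (not isolated)
10 | oxaphosphetane fused across C2–C3 of 4,6-dibromoindoline (O on C2, PPh3 phosphorus on C3; cis-fused, racemic, one enantiomer drawn) | Brc1cc(Br)c2[C@@H]3[C@H](Nc2c1)OP3(c1ccccc1)(c1ccccc1)c1ccccc1 | intermediate (not isolated)
11 | 4,6-dibromo-1H-indole | Brc1cc(Br)c2cc[nH]c2c1 | intermediate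
12 | 3,4,6-tribromo-1H-indole | Brc1cc(Br)c2c(Br)c[nH]c2c1 | intermediate (not isolated)
13 | 2,3,4,6-tetrabromo-1H-indole | Brc1cc(Br)c2c(Br)c(Br)[nH]c2c1 | target

Total step count: 6. Longest linear sequence: 6 steps (1 to 13).

Steps most likely to fail

1. Step 5. The base may be consumed at the formamide N–H, leaving an amidate that does not accept the ylide carbon, or the ylide may be protonated or hydrolysed before ring closure, so that C2=C3 does not form. The fallback moves the ring closure to N1–C2 and sets out from 1. Heating 1 with N,N-dimethylformamide dimethyl acetal in DMF at 110 °C should condense the acidic methyl group to (E)-2-(2,4-dibromo-6-nitrophenyl)-N,N-dimethylethenamine F1. Reduction of the nitro group with iron in acetic acid at 80 °C then lets the new aniline add to the enamine carbon and lose dimethylamine (Leimgruber–Batcho indole synthesis). The fallback comes back to the route at 11.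

2. Step 6. The pyrrole ring may be oxidised instead of substituted (bromoindolenine intermediates trapped by adventitious water), the reaction may stall after the first bromination, or the N–H 2,3-dibromoindole may decompose under acid or light during isolation. The fallback introduces the C2 bromine by deoxybromination of a lactam and sets out from 11.
   - Pyridinium tribromide (3 equiv) in t-BuOH/water should give 3,3,4,6-tetrabromo-1,3-dihydro-2H-indol-2-one F2.
   - Zinc dust in acetic acid at rt should remove only the two bromines next to the carbonyl and give 4,6-dibromo-1,3-dihydro-2H-indol-2-one F3.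
   - POBr3 with imidazole in 1,2-dichloroethane at 80 °C should convert the lactam, through its imidoyl bromide, into 2,4,6-tribromo-1H-indole F4.
   - One equivalent of NBS in DMF at 0 °C then brominates C3, and the fallback comes back at 13.

3. Step 3. The benzylic C–P bond may be cleaved during or after the reduction (loss of triphenylphosphine from the electron-rich 2-aminobenzyl salt, or reductive fission), or the polar salt may be lost in the iron residues with scrambling of its counter-ion. The fallback reduces the nitro group before phosphorus is introduced and sets out from 3. Hydrolysis with CaCO3 in dioxane/water at reflux should give (2,4-dibromo-6-nitrophenyl)methanol F5. Iron powder and NH4Cl in EtOH/water at 80 °C should reduce it to (2-amino-4,6-dibromophenyl)methanol F6, a neutral compound that is easy to extract. Heating F6 with triphenylphosphine hydrobromide in acetonitrile should replace the benzylic hydroxyl by the phosphonium group, and the fallback comes back at 6.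

Further compounds
F1 | step 5 | (E)-2-(2,4-dibromo-6-nitrophenyl)-N,N-dimethylethenamine | CN(C)/C=C/c1c(Br)cc(Br)cc1[N+](=O)[O-]
F2 | step 6 | 3,3,4,6-tetrabromo-1,3-dihydro-2H-indol-2-one | O=C1Nc2cc(Br)cc(Br)c2C1(Br)Br
F3 | step 6 | 4,6-dibromo-1,3-dihydro-2H-indol-2-one | O=C1Cc2c(Br)cc(Br)cc2N1
F4 | step 6 | 2,4,6-tribromo-1H-indole | Brc1cc(Br)c2cc(Br)[nH]c2c1
F5 | step 3 | (2,4-dibromo-6-nitrophenyl)methanol | OCc1c(Br)cc(Br)cc1[N+](=O)[O-]
F6 | step 3 | (2-amino-4,6-dibromophenyl)methanol | Nc1cc(Br)cc(Br)c1CO
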